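**Retrosynthetic overview**
1. The cinnamate is closed last by a Horner–Wadsworth–Emmons reaction of a 6-O-phosphonoacetate with benzaldehyde; the 4α,15-diol comes from α-face dihydroxylation of a 4(15)-alkene, and the 6β-OH from α-face hydride reduction of a 6-ketone.
2. The trans-fused 4(15)-en-6-one comes from the conjugated 4-en-6-one: C7 is set by kinetic protonation, C5 by photodeconjugation and ketonisation.
3. Ring B is formed by one-carbon ring expansion of a cyclopentanone with 1-diazo-2-methylpropane, which brings in C7 and the isopropyl group.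
4. Ring A is formed before that by gold-catalysed 6-exo-dig cyclisation of an enol carbamate onto a terminal alkyne (C4–C5 bond, exocyclic methylene).
5. The C1/C10 pair comes from a Hoppe homoaldol reaction of an (S)-cyclopentenyl carbamate with pent-4-ynal. Ring order: cyclopentene (bought), then ring A, then ring B by expansion.

Assumption: C1–C15 in the text are eudesmane locants, and the lithium-to-titanium exchange in step 3 is taken to go with inversion, as is usual for lithiated allyl carbamates (if it went with retention, the enantiomer of 2 would be made with the enantiomeric oxazaborolidine).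

**Route**

Step 1
Reactants: 1 3-methylcyclopent-2-en-1-one
Product: 2 (1S)-3-methylcyclopent-2-en-1-ol
Conditions: (R)-1-methyl-3,3-diphenyltetrahydro-1H,3H-pyrrolo[1,2-c][1,3,2]oxazaborole (10 mol%), BH3·SMe2, THF, −20 °C
Reagents that add atoms: none
Why: Corey–Bakshi–Shibata reduction; the oxazaborolidine–borane complex delivers hydride 1,2 to one carbonyl face (alkene arm as the large group) and gives the (S)-allylic alcohol, the source of all absolute stereochemistry.

Step 2
Reactants: 2 (1S)-3-methylcyclopent-2-en-1-ol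
Product: 3 (1S)-3-methylcyclopent-2-en-1-yl N,N-di(propan-2-yl)carbamate
Conditions: i-Pr2NCOCl, pyridine, 90 °C
Reagents that add atoms: N,N-di(propan-2-yl)carbamoyl chloride CC(C)N(C(C)C)C(Cl)=O
Why: O-carbamoylation of a secondary alcohol; no stereocentre is touched and the carbamate directs and stabilises the α-lithiation of step 3.

Step 3
Reactants: 3 (1S)-3-methylcyclopent-2-en-1-yl N,N-di(propan-2-yl)carbamate; 4 pent-4-ynal
Product: 7 (3R)-3-[(1R)-1-hydroxypent-4-yn-1-yl]-3-methylcyclopent-1-en-1-yl N,N-di(propan-2-yl)carbamate, via lithiated carbamate 5 (not isolated), via allyltitanium reagent 6 (not isolated)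
Conditions: s-BuLi, TMEDA, Et2O, −78 °C; ClTi(Oi-Pr)3, −78 °C; then 4, −78 °C to rt; aq. NH4Cl
Reagents that add atoms: none
Why: Hoppe homoaldol reaction; the allyltitanium adds to the aldehyde at the γ-carbon through a chair transition state (aldehyde chain equatorial, ring CH2 axial, methyl equatorial), which sets C1 (R) and quaternary C10 (R) together and leaves a regiodefined enol carbamate at C5=C6.

Step 4
Reactants: 7 (3R)-3-[(1R)-1-hydroxypent-4-yn-1-yl]-3-methylcyclopent-1-en-1-yl N,N-di(propan-2-yl)carbamate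
Product: 8 (3R)-3-methyl-3-[(1R)-1-(triethylsilyloxy)pent-4-yn-1-yl]cyclopent-1-en-1-yl N,N-di(propan-2-yl)carbamate
Conditions: Et3SiOTf, 2,6-lutidine, CH2Cl2, −78 to 0 °C
Reagents that add atoms: triethylsilyl trifluoromethanesulfonate CC[Si](CC)(CC)OS(=O)(=O)C(F)(F)F
Why: O-silylation of the hindered secondary alcohol; it stops 5-exo O-attack on the gold-activated alkyne in step 5 and keeps C1–OH masked until step 9.

Step 5
Reactants: 8 (3R)-3-methyl-3-[(1R)-1-(triethylsilyloxy)pent-4-yn-1-yl]cyclopent-1-en-1-yl N,N-di(propan-2-yl)carbamate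
Product: 9 (3aR,4R,7aR)-3a-methyl-7-methylidene-4-(triethylsilyloxy)octahydro-1H-inden-1-one
Conditions: Ph3PAuNTf2 (5 mol%), acetone/H2O (20:1), 40 °C
Reagents that add atoms: water O
Why: Proposed new method: a monovalent-gold-catalysed Conia-ene-type carbocyclisation in which an enol carbamate, not a silyl enol ether, is the π-nucleophile; C5 attacks the gold-bound terminal alkyne 6-exo-dig (forming C4–C5 and ring A, necessarily cis-fused), water hydrates the carbamoyloxy-stabilised cation at C6 to release the ketone with i-Pr2NH and CO2, and protodeauration gives the exocyclic methylene without base, so the terminal alkyne is tolerated; the closest known reaction is the gold-catalysed cyclisation of silyl enol ethers onto alkynes.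

Step 6
Reactants: 9 (3aR,4R,7aR)-3a-methyl-7-methylidene-4-(triethylsilyloxy)octahydro-1H-inden-1-one
Product: 11 (4aR,5R)-4a,8-dimethyl-2-(propan-2-yl)-5-(triethylsilyloxy)-3,4,4a,5,6,7-hexahydronaphthalen-1(2H)-one (C2 epimers), via ring-expanded ketone 10 (not isolated)
Conditions: i-PrCHN2 (freshly prepared, 1.5 equiv), Sc(OTf)3 (10 mol%), toluene, −78 to −30 °C; then DBU, 40 °C
Reagents that add atoms: 1-diazo-2-methylpropane CC(C)C=[N+]=[N-]
Why: Lewis-acid-catalysed diazoalkane–ketone homologation (Tiffeneau–Demjanov-type 1,2-shift); the diazo carbon adds to C6, the less substituted C8 migrates with loss of N2 so that the five-membered ketone becomes ring B with C7 and its isopropyl group in place, and DBU then moves the exocyclic alkene into conjugation, which erases the cis fusion and converges the mixture on one enone skeleton.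

Step 7
Reactants: 11 (4aR,5R)-4a,8-dimethyl-2-(propan-2-yl)-5-(triethylsilyloxy)-3,4,4a,5,6,7-hexahydronaphthalen-1(2H)-one (C2 epimers)
Product: 15 (1R,2S,4aR,5R,8aS)-4a-methyl-8-methylidene-2-(propan-2-yl)-5-(triethylsilyloxy)decahydronaphthalen-1-ol, via lithium dienolate 12 (not isolated), via C7-defined enone 13 (not isolated), via deconjugated ketone 14 (not isolated)
Conditions: LiN(i-Pr)2, THF, −78 °C; AcOH (2 equiv), −78 °C; hν (350 nm), THF/MeOH, 0 °C; then CeCl3·7H2O, NaBH4, −40 to 0 °C
Reagents that add atoms: none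
Why: Kinetic α′-deprotonation and axial (α-face) protonation of the cross-conjugated enolate make the isopropyl group equatorial (C7 S); photodeconjugation (photoenolisation by 1,5-H transfer from the C15 methyl syn to the carbonyl, then ketonisation at C5 anti to the angular methyl) gives the trans-fused 4(15)-en-6-one; Luche reduction then attacks C6 from the α face, because the β face is blocked by the axial C10 methyl, and gives the axial 6β-alcohol.

Step 8
Reactants: 15 (1R,2S,4aR,5R,8aS)-4a-methyl-8-methylidene-2-(propan-2-yl)-5-(triethylsilyloxy)decahydronaphthalen-1-ol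
Product: 16 (1R,2S,4aR,5R,8aS)-4a-methyl-8-methylidene-2-(propan-2-yl)-5-(triethylsilyloxy)decahydronaphthalen-1-yl 2-(diethoxyphosphoryl)acetate
Conditions: (EtO)2P(O)CH2CO2H, DCC, DMAP, CH2Cl2, rt to 40 °C
Reagents that add atoms: 2-(diethoxyphosphoryl)acetic acid CCOP(=O)(CC(=O)O)OCC
Why: Steglich esterification; the carbodiimide-activated phosphonoacetic acid is small and reactive enough for the hindered axial 6β-alcohol, the only free hydroxyl.

Step 9
Reactants: 16 (1R,2S,4aR,5R,8aS)-4a-methyl-8-methylidene-2-(propan-2-yl)-5-(triethylsilyloxy)decahydronaphthalen-1-yl 2-(diethoxyphosphoryl)acetate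
Product: 18 (1R,2S,4aR,5R,8R,8aS)-5,8-dihydroxy-8-(hydroxymethyl)-4a-methyl-2-(propan-2-yl)decahydronaphthalen-1-yl 2-(diethoxyphosphoryl)acetate, via silyl-protected diol 17 (not isolated)
Conditions: OsO4 (2 mol%), N-methylmorpholine N-oxide, acetone/H2O, rt; then 1 M HCl, THF, rt
Reagents that add atoms: N-methylmorpholine N-oxide C[N+]1([O-])CCOCC1; water O
Why: Upjohn dihydroxylation of the only alkene from the α face (equatorial attack, the β face being shielded by the axial C10 methyl and the 6β-ester) sets C4 (R) with 4α-OH and axial CH2OH, and the acid then cleaves the triethylsilyl ether.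

Step 10
Reactants: 18 (1R,2S,4aR,5R,8R,8aS)-5,8-dihydroxy-8-(hydroxymethyl)-4a-methyl-2-(propan-2-yl)decahydronaphthalen-1-yl 2-(diethoxyphosphoryl)acetate; 19 benzaldehyde
Product: 20 (1R,2S,4aR,5R,8R,8aS)-5,8-dihydroxy-8-(hydroxymethyl)-4a-methyl-2-(propan-2-yl)decahydronaphthalen-1-yl (2E)-3-phenylprop-2-enoate
Conditions: PhCHO, LiCl, DBU, MeCN, rt
Reagents that add atoms: none
Why: Horner–Wadsworth–Emmons olefination under Masamune–Roush conditions; the stabilised phosphonate anion and an aryl aldehyde give the (E)-cinnamate under mild base that the free triol tolerates.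

**Compound list**
1 | 3-methylcyclopent-2-en-1-one | CC1=CC(=O)CC1 | starting material
2 | (1S)-3-methylcyclopent-2-en-1-ol | O[C@@H]1C=C(C)CC1 | intermediate
3 | (1S)-3-methylcyclopent-2-en-1-yl N,N-di(propan-2-yl)carbamate | CC(C)N(C(C)C)C(=O)O[C@@H]1C=C(C)CC1 | intermediate
4 | pent-4-ynal | O=CCCC#C | starting material
5 | 1-lithio-3-methylcyclopent-2-en-1-yl N,N-di(propan-2-yl)carbamate (lithium in place of the former C–H) | [Li][C@@]1(OC(=O)N(C(C)C)C(C)C)C=C(C)CC1 | intermediate
6 | 3-methyl-1-[tri(propan-2-yloxy)titanio]cyclopent-2-en-1-yl N,N-di(propan-2-yl)carbamate (titanium on the opposite ring face) | CC(C)O[Ti](OC(C)C)(OC(C)C)[C@]1(OC(=O)N(C(C)C)C(C)C)C=C(C)CC1 | intermediate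
7 | (3R)-3-[(1R)-1-hydroxypent-4-yn-1-yl]-3-methylcyclopent-1-en-1-yl N,N-di(propan-2-yl)carbamate | C1C[C@@](C=C1OC(=O)N(C(C)C)C(C)C)(C)[C@H](O)CCC#C | intermediate
8 | (3R)-3-methyl-3-[(1R)-1-(triethylsilyloxy)pent-4-yn-1-yl]cyclopent-1-en-1-yl N,N-di(propan-2-yl)carbamate | C1C[C@@](C=C1OC(=O)N(C(C)C)C(C)C)(C)[C@H](O[Si](CC)(CC)CC)CCC#C | intermediate
9 | (3aR,4R,7aR)-3a-methyl-7-methylidene-4-(triethylsilyloxy)octahydro-1H-inden-1-one (cis-fused) | C1C[C@@]2(C)[C@H](O[Si](CC)(CC)CC)CCC(=C)[C@H]2C1=O | intermediate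
10 | (4aR,5R,8aR)-4a-methyl-8-methylidene-2-(propan-2-yl)-5-(triethylsilyloxy)octahydronaphthalen-1(2H)-one (C2 epimers) | CC(C)C1CC[C@@]2(C)[C@H](O[Si](CC)(CC)CC)CCC(=C)[C@H]2C1=O | intermediate
11 | (4aR,5R)-4a,8-dimethyl-2-(propan-2-yl)-5-(triethylsilyloxy)-3,4,4a,5,6,7-hexahydronaphthalen-1(2H)-one (C2 epimers) | CC(C)C1CC[C@@]2(C)[C@H](O[Si](CC)(CC)CC)CCC(C)=C2C1=O | intermediate
12 | lithium enolate of 11 towards C2 (cross-conjugated dienolate) | CC(C)C=1CC[C@@]2(C)[C@H](O[Si](CC)(CC)CC)CCC(C)=C2C=1O[Li] | intermediate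
13 | (2S,4aR,5R)-4a,8-dimethyl-2-(propan-2-yl)-5-(triethylsilyloxy)-3,4,4a,5,6,7-hexahydronaphthalen-1(2H)-one | CC(C)[C@@H]1CC[C@@]2(C)[C@H](O[Si](CC)(CC)CC)CCC(C)=C2C1=O | intermediate
14 | (2S,4aR,5R,8aS)-4a-methyl-8-methylidene-2-(propan-2-yl)-5-(triethylsilyloxy)octahydronaphthalen-1(2H)-one (trans-fused) | CC(C)[C@@H]1CC[C@@]2(C)[C@H](O[Si](CC)(CC)CC)CCC(=C)[C@@H]2C1=O | intermediate
15 | (1R,2S,4aR,5R,8aS)-4a-methyl-8-methylidene-2-(propan-2-yl)-5-(triethylsilyloxy)decahydronaphthalen-1-ol | CC(C)[C@@H]1CC[C@@]2(C)[C@H](O[Si](CC)(CC)CC)CCC(=C)[C@@H]2[C@@H]1O | intermediate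
16 | (1R,2S,4aR,5R,8aS)-4a-methyl-8-methylidene-2-(propan-2-yl)-5-(triethylsilyloxy)decahydronaphthalen-1-yl 2-(diethoxyphosphoryl)acetate | CC(C)[C@@H]1CC[C@@]2(C)[C@H](O[Si](CC)(CC)CC)CCC(=C)[C@@H]2[C@@H]1OC(=O)CP(=O)(OCC)OCC | intermediate
17 | (1R,2S,4aR,5R,8R,8aS)-8-hydroxy-8-(hydroxymethyl)-4a-methyl-2-(propan-2-yl)-5-(triethylsilyloxy)decahydronaphthalen-1-yl 2-(diethoxyphosphoryl)acetate | CC(C)[C@@H]1CC[C@@]2(C)[C@H](O[Si](CC)(CC)CC)CC[C@](O)(CO)[C@@H]2[C@@H]1OC(=O)CP(=O)(OCC)OCC | intermediate
18 | (1R,2S,4aR,5R,8R,8aS)-5,8-dihydroxy-8-(hydroxymethyl)-4a-methyl-2-(propan-2-yl)decahydronaphthalen-1-yl 2-(diethoxyphosphoryl)acetate | CC(C)[C@@H]1CC[C@@]2(C)[C@H](O)CC[C@](O)(CO)[C@@H]2[C@@H]1OC(=O)CP(=O)(OCC)OCC | intermediate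
19 | benzaldehyde | O=Cc1ccccc1 | starting material
20 | (1R,2S,4aR,5R,8R,8aS)-5,8-dihydroxy-8-(hydroxymethyl)-4a-methyl-2-(propan-2-yl)decahydronaphthalen-1-yl (2E)-3-phenylprop-2-enoate (CNP0114365.1) | CC(C)[C@@H]1CC[C@@]2(C)[C@H](O)CC[C@](O)(CO)[C@@H]2[C@@H]1OC(=O)/C=C/c1ccccc1 | target

**Step count and risks**
Total steps: 10. Longest linear sequence: 10 (from 1; 4 and 19 enter along the way).

The three steps most likely to fail:

Step 5 (the proposed new gold cyclisation). The enol carbamate may be too weak a nucleophile, the cation may lose a proton instead of being hydrated, or the released amine may slow the catalyst. The fallback sets out from 8 and comes back at 9. MeLi (3.2 equiv, THF, 0 °C) cleaves the carbamate and gives the lithium enolate, with the alkyne also lithiated, F1. t-BuMe2SiCl with HMPA at −78 °C silylates the enolate oxygen to give the tert-butyldimethylsilyl enol ether F2 (the acetylide is reprotonated on work-up). Ph3PAuCl/AgBF4 in CH2Cl2/MeOH then brings about the known 6-exo-dig cyclisation of a silyl enol ether onto a terminal alkyne to give 9.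

Step 6 (ring expansion). The α-branched, hindered cyclopentanone may react sluggishly with the secondary diazoalkane, or C5 may compete as the migrating carbon. The fallback sets out from 9 and comes back at 11. Me3SiCHN2 with BF3·OEt2 (CH2Cl2, −78 °C) does the one-carbon homologation with the smaller reagent, and K2CO3 in MeOH removes the C-silyl group and conjugates the alkene to give the isopropyl-free enone F3. LiN(i-Pr)2 in THF/DMPU at −78 °C then forms the α′-enolate, which is alkylated with 2-iodopropane to give 11 (a modest yield is expected for the secondary iodide).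

Step 7 (setting C7 and C5, then reduction). The kinetic protonation at C7 rests on a moderate axial preference, deprotonation may occur at the γ-carbon instead of C7, and the photodeconjugation may be inefficient. The fallback sets out from 11 and comes back at 15. 2-Iodoxybenzoic acid (DMSO/toluene, 70 °C) dehydrogenates C7–C8 to the cross-conjugated dienone F4. H2 over Pd/C adds to the less substituted C7=C8 bond from the α face and gives 13, so C7 is set by syn addition of hydrogen and not by protonation. Lithium 2,2,6,6-tetramethylpiperidide with HMPA (THF, −78 °C) removes the C15 proton syn to the carbonyl to give the extended lithium dienolate F5, and kinetic α-protonation with AcOH at −78 °C gives 14. NaBH4/CeCl3 then gives 15.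

Further compounds
F1 | step 5 | dilithium enolate–acetylide from 8 after loss of the carbamoyl group | C1C[C@@](C=C1O[Li])(C)[C@H](O[Si](CC)(CC)CC)CCC#C[Li]
F2 | step 5 | tert-butyl-dimethyl-{[(3R)-3-methyl-3-[(1R)-1-(triethylsilyloxy)pent-4-yn-1-yl]cyclopent-1-en-1-yl]oxy}silane | C1C[C@@](C=C1O[Si](C)(C)C(C)(C)C)(C)[C@H](O[Si](CC)(CC)CC)CCC#C
F3 | step 6 | (4aR,5R)-4a,8-dimethyl-5-(triethylsilyloxy)-3,4,4a,5,6,7-hexahydronaphthalen-1(2H)-one | C1CC[C@@]2(C)[C@H](O[Si](CC)(CC)CC)CCC(C)=C2C1=O
F4 | step 7 | (4aR,5R)-4a,8-dimethyl-2-(propan-2-yl)-5-(triethylsilyloxy)-4a,5,6,7-tetrahydronaphthalen-1(4H)-one | CC(C)C1=CC[C@@]2(C)[C@H](O[Si](CC)(CC)CC)CCC(C)=C2C1=O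
F5 | step 7 | extended lithium dienolate of 13 (C1=C8a enolate, exocyclic C8 methylidene) | CC(C)[C@@H]1CC[C@@]2(C)[C@H](O[Si](CC)(CC)CC)CCC(=C)C2=C1O[Li]
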